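**Retrosynthetic overview**
1. The strategy rests on C2 of ring C: a carbinol carbon (O1–C2) bonded only to C3 and to C1' of ring B. It can therefore be inserted as a CHCl unit between a boron atom on C3 and a ring B aryl nucleophile. C3, a carbinol carbon between C2 and the benzylic C4 on ring A, is inserted the same way one cycle earlier.
2. Last disconnections: the galloyl ester at O3' (after desilylation), then ring C at O1–C2 by Mitsunobu closure with inversion from a (1S,2S) syn carbinol/benzyl ether carrying a free ring A phenol.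
3. Key disconnection: C2–C3 and C2–C1' by LiCHCl2 insertion into the C3–B bond of the alpha-benzyloxy boronic ester 9, then aryl transfer from the ring B Grignard reagent 15. The (R,R)-diol on boron controls C2 as it controlled C3.
4. Boronic ester 9 comes from ring A by three successive shifts to carbon: aryl to CH2 (chloromethylboronate 5), C4 to C3 (LiCHCl2), and benzyloxide displacement of chloride.
5. Rings A and B and the galloyl ring are bought as aromatic compounds; ring C is the only ring formed (step 13).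

Key step: step 10

Assumption: the (R,R)-diol directs LiCHCl2 insertion to the (alpha-S)-chloro boronic ester (Cl > C > B), the usual sense for C2-symmetric (R,R)-1,2-diol boronic esters; if the sense proves opposite, the (S,S)-diol is used throughout.

**Route**

Step 1
Reactants: 1 3,5-bis(benzyloxy)phenol
Product: 2 1,3-bis(benzyloxy)-5-(methoxymethoxy)benzene
Conditions: NaH, MOMCl, DMF, 0 → 20 °C
Reagents that add atoms: chloromethyl methyl ether, COCCl
Why: Williamson-type O-alkylation of the sodium phenoxide with a hard electrophile should give the aryl MOM ether, which directs the metalation in step 3 and later releases O1.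

Step 2
Reactants: 3 (1R,2R)-1,2-dicyclohexylethane-1,2-diol
Product: 5 (4R,5R)-2-(chloromethyl)-4,5-dicyclohexyl-1,3,2-dioxaborolane, via diisopropyl (chloromethyl)boronate 4 (not isolated)
Conditions: BrCH2Cl, B(OiPr)3, n-BuLi, THF, −78 °C; MeSO3H, −78 → 20 °C; then 3, 20 °C
Reagents that add atoms: bromochloromethane, ClCBr; triisopropyl borate, CC(C)OB(OC(C)C)OC(C)C
Why: LiCH2Cl formed by Br/Li exchange is trapped in situ by the borate, acid releases 4, and transesterification with the diol gives the cyclic ester, the established preparation of (chloromethyl)boronic esters.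

Step 3
Reactants: 2 1,3-bis(benzyloxy)-5-(methoxymethoxy)benzene; 5 (4R,5R)-2-(chloromethyl)-4,5-dicyclohexyl-1,3,2-dioxaborolane
Product: 7 (4R,5R)-2-[2,4-bis(benzyloxy)-6-(methoxymethoxy)benzyl]-4,5-dicyclohexyl-1,3,2-dioxaborolane, via 2,4-bis(benzyloxy)-6-(methoxymethoxy)phenyllithium 6 (not isolated)
Conditions: n-BuLi, THF, 0 °C; then 5, −78 → 20 °C
Reagents that add atoms: none
Why: Directed ortho-metalation next to the chelating OMOM group (its two flanking positions are equivalent, each also activated by OBn) gives 6, whose borate with 5 undergoes a 1,2-aryl shift with loss of chloride (halomethylboronate homologation), forming C4a–C4 without a labile trialkoxybenzyl halide.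

Step 4
Reactants: 7 (4R,5R)-2-[2,4-bis(benzyloxy)-6-(methoxymethoxy)benzyl]-4,5-dicyclohexyl-1,3,2-dioxaborolane
Product: 8 (4R,5R)-2-{(1S)-1-chloro-2-[2,4-bis(benzyloxy)-6-(methoxymethoxy)phenyl]ethyl}-4,5-dicyclohexyl-1,3,2-dioxaborolane
Conditions: CH2Cl2, n-BuLi, THF, −100 °C; 7; ZnCl2, −100 → 20 °C
Reagents that add atoms: dichloromethane, ClCCl (delivered as LiCHCl2)
Why: Matteson homologation: LiCHCl2 adds to boron and ZnCl2 promotes the 1,2-shift of C4 with loss of one diastereotopic chloride, the (R,R)-diol setting C3 as the (S)-chloride.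

Step 5
Reactants: 8 (4R,5R)-2-{(1S)-1-chloro-2-[2,4-bis(benzyloxy)-6-(methoxymethoxy)phenyl]ethyl}-4,5-dicyclohexyl-1,3,2-dioxaborolane
Product: 9 (4R,5R)-2-{(1R)-1-(benzyloxy)-2-[2,4-bis(benzyloxy)-6-(methoxymethoxy)phenyl]ethyl}-4,5-dicyclohexyl-1,3,2-dioxaborolane
Conditions: BnOH, n-BuLi, THF, 0 °C; then 8, THF/DMSO, −78 → 20 °C
Reagents that add atoms: benzyl alcohol, OCc1ccccc1 (used as LiOBn)
Why: Benzyloxide adds to boron and migrates to carbon anti to chloride (stereospecific 1,2-shift, inversion), giving the alpha-benzyloxy boronic ester whose C3 already has the geometry of 3S in the target (descriptor R here because carbon outranks boron).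

Step 6
Reactants: 10 5-bromo-2-hydroxybenzaldehyde
Product: 11 2-(benzyloxy)-5-bromobenzaldehyde
Conditions: BnBr, K2CO3, DMF, 20 °C
Reagents that add atoms: benzyl bromide, BrCc1ccccc1
Why: Williamson etherification of the phenol places the benzyl ether para to bromine, so it becomes O4'.

Step 7
Reactants: 11 2-(benzyloxy)-5-bromobenzaldehyde
Product: 13 2-(benzyloxy)-5-bromophenol, via 2-(benzyloxy)-5-bromophenyl formate 12 (not isolated)
Conditions: mCPBA, CH2Cl2, 20 °C; then K2CO3 (cat.), MeOH, 20 °C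
Reagents that add atoms: 3-chloroperoxybenzoic acid, O=C(OO)c1cccc(Cl)c1
Why: Baeyer–Villiger oxidation with migration of the ortho-alkoxyaryl group gives the formate, and methanolysis frees the phenol, fixing the future O3' meta to bromine without regiochemical ambiguity.

Step 8
Reactants: 13 2-(benzyloxy)-5-bromophenol
Product: 14 [2-(benzyloxy)-5-bromophenoxy]triisopropylsilane
Conditions: TIPSCl, imidazole, DMF, 20 °C
Reagents that add atoms: chlorotriisopropylsilane, CC(C)[Si](Cl)(C(C)C)C(C)C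
Why: Silylation of the phenol gives a bulky aryl silyl ether that should tolerate Grignard formation, cold basic peroxide and Mitsunobu conditions and is orthogonal to benzyl ethers.

Step 9
Reactants: 14 [2-(benzyloxy)-5-bromophenoxy]triisopropylsilane
Product: 15 [4-(benzyloxy)-3-(triisopropylsilyloxy)phenyl]magnesium bromide
Conditions: Mg turnings, I2 (cat.), THF, 50 °C
Reagents that add atoms: magnesium, [Mg]
Why: Insertion of magnesium into the aryl C–Br bond (Grignard formation) leaves the silyl and benzyl ethers untouched; the solution is used directly.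

Step 10
Reactants: 9 (4R,5R)-2-{(1R)-1-(benzyloxy)-2-[2,4-bis(benzyloxy)-6-(methoxymethoxy)phenyl]ethyl}-4,5-dicyclohexyl-1,3,2-dioxaborolane; 15 [4-(benzyloxy)-3-(triisopropylsilyloxy)phenyl]magnesium bromide
Product: 17 (4R,5R)-2-{(1S,2S)-2-(benzyloxy)-1-[4-(benzyloxy)-3-(triisopropylsilyloxy)phenyl]-3-[2,4-bis(benzyloxy)-6-(methoxymethoxy)phenyl]propyl}-4,5-dicyclohexyl-1,3,2-dioxaborolane, via (1S,2S)-alpha-chloro boronic ester 16 (not isolated)
Conditions: CH2Cl2, n-BuLi, THF, −100 °C; 9; ZnCl2 (0.6 equiv), −100 → 20 °C; then 15 (2.5 equiv), THF, −78 → 20 °C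
Reagents that add atoms: dichloromethane, ClCCl (delivered as LiCHCl2)
Why: LiCHCl2 adds to boron of 9 and the ZnCl2-assisted 1,2-shift carries C3, with retention, onto the dichloromethyl carbon while one diastereotopic chloride leaves, giving 16 (C2–C3); 15 then forms a second borate and the ring B aryl group migrates anti to the remaining chloride, forming C2–C1' with inversion at C2. The closest known reaction type is the Matteson homologation of a chiral diol boronic ester followed by Grignard displacement of the alpha-chloride, as used for chain extension of alpha-benzyloxy boronic esters. No ring closes in this step. The new stereocentre C2 is controlled by the C2-symmetric (R,R)-diol on boron, which selects the chloride lost in the first shift, and by the stereospecific inversion in the second (descriptor 1S in both 16 and 17 because chlorine ranks above C3 and aryl below it); C3 keeps its geometry and its descriptor changes to S only because C2 now outranks C4. The step needs migration to outrun beta-elimination of boron and the C3 benzyloxy group, and needs 16 not to epimerise by chloride exchange; the poor leaving ability of benzyloxide, sub-stoichiometric ZnCl2, temperatures at or below 20 °C and immediate consumption of 16 by excess 15 should secure this.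

Step 11
Reactants: 17 (4R,5R)-2-{(1S,2S)-2-(benzyloxy)-1-[4-(benzyloxy)-3-(triisopropylsilyloxy)phenyl]-3-[2,4-bis(benzyloxy)-6-(methoxymethoxy)phenyl]propyl}-4,5-dicyclohexyl-1,3,2-dioxaborolane
Product: 18 (1S,2S)-2-(benzyloxy)-1-[4-(benzyloxy)-3-(triisopropylsilyloxy)phenyl]-3-[2,4-bis(benzyloxy)-6-(methoxymethoxy)phenyl]propan-1-ol
Conditions: 30% H2O2, aq. NaOH, THF, 0 °C
Reagents that add atoms: hydrogen peroxide, OO
Why: Boronic ester oxidation, in which hydroperoxide adds to boron and C2 shifts from boron to oxygen with retention, should give the syn (1S,2S) carbinol/benzyl ether and return diol 3; the cold, brief basic conditions should spare the aryl silyl ether.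

Step 12
Reactants: 18 (1S,2S)-2-(benzyloxy)-1-[4-(benzyloxy)-3-(triisopropylsilyloxy)phenyl]-3-[2,4-bis(benzyloxy)-6-(methoxymethoxy)phenyl]propan-1-ol
Product: 20 3,5-bis(benzyloxy)-2-{(2S,3S)-2-(benzyloxy)-3-[4-(benzyloxy)-3-(triisopropylsilyloxy)phenyl]-3-hydroxypropyl}phenol, via bis(trimethylsilyl) ether 19 (not isolated)
Conditions: TMSOTf, 2,2'-bipyridyl, MeCN, 0 → 20 °C; then H2O, citric acid (cat.), MeOH, 20 °C
Reagents that add atoms: none
Why: The silyl triflate/bipyridyl pair converts an aromatic MOM ether into the aryl TMS ether under buffered aprotic conditions (acetal cleavage) while masking the carbinol as its TMS ether, and mild aqueous acid then hydrolyses both Si–O bonds, avoiding the strong protic acid that could ionise the electron-rich benzylic carbinol.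

Step 13
Reactants: 20 3,5-bis(benzyloxy)-2-{(2S,3S)-2-(benzyloxy)-3-[4-(benzyloxy)-3-(triisopropylsilyloxy)phenyl]-3-hydroxypropyl}phenol
Product: 21 (2R,3S)-3,5,7-tris(benzyloxy)-2-[4-(benzyloxy)-3-(triisopropylsilyloxy)phenyl]chromane
Conditions: PPh3, DIAD, THF (dilute), 0 → 20 °C
Reagents that add atoms: none
Why: Mitsunobu etherification: the phenol is the only acidic pronucleophile and the benzylic carbinol the only free alcohol, so intramolecular SN2 displacement of the oxyphosphonium group closes ring C (6-exo-tet, O1–C2) with inversion, turning the syn (1S,2S) array into the 2,3-trans (2R,3S) flavan.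

Step 14
Reactants: 21 (2R,3S)-3,5,7-tris(benzyloxy)-2-[4-(benzyloxy)-3-(triisopropylsilyloxy)phenyl]chromane
Product: 22 2-(benzyloxy)-5-[(2R,3S)-3,5,7-tris(benzyloxy)chroman-2-yl]phenol
Conditions: Bu4NF, THF, 0 °C
Reagents that add atoms: none
Why: Fluoride-mediated desilylation cleaves only the aryl O–Si bond, freeing O3' as the single phenol.

Step 15
Reactants: 22 2-(benzyloxy)-5-[(2R,3S)-3,5,7-tris(benzyloxy)chroman-2-yl]phenol; 23 3,4,5-tris(benzyloxy)benzoic acid
Product: 24 2-(benzyloxy)-5-[(2R,3S)-3,5,7-tris(benzyloxy)chroman-2-yl]phenyl 3,4,5-tris(benzyloxy)benzoate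
Conditions: EDC·HCl, DMAP, CH2Cl2, 20 °C
Reagents that add atoms: none
Why: Steglich esterification acylates the only free hydroxyl group with the perbenzylated gallic acid.

Step 16
Reactants: 24 2-(benzyloxy)-5-[(2R,3S)-3,5,7-tris(benzyloxy)chroman-2-yl]phenyl 3,4,5-tris(benzyloxy)benzoate
Product: 25 2-hydroxy-5-[(2R,3S)-3,5,7-trihydroxychroman-2-yl]phenyl 3,4,5-trihydroxybenzoate
Conditions: H2 (1 atm), Pd(OH)2 on carbon, THF/EtOAc, 20 °C
Reagents that add atoms: none
Why: Hydrogenolysis of all seven benzyl ethers under neutral conditions should leave the aryl ester, the flavan O1–C2 bond and both stereocentres intact, and the base-free, non-nucleophilic medium is chosen to prevent galloyl migration to O4'.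

**Compound list**
1 | 3,5-bis(benzyloxy)phenol | Oc1cc(OCc2ccccc2)cc(OCc2ccccc2)c1 | starting material
2 | 1,3-bis(benzyloxy)-5-(methoxymethoxy)benzene | COCOc1cc(OCc2ccccc2)cc(OCc2ccccc2)c1 | intermediate
3 | (1R,2R)-1,2-dicyclohexylethane-1,2-diol | O[C@H](C1CCCCC1)[C@H](O)C1CCCCC1 | starting material
4 | diisopropyl (chloromethyl)boronate | ClCB(OC(C)C)OC(C)C | intermediate
5 | (4R,5R)-2-(chloromethyl)-4,5-dicyclohexyl-1,3,2-dioxaborolane | ClCB1O[C@H](C2CCCCC2)[C@@H](C2CCCCC2)O1 | intermediate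
6 | 2,4-bis(benzyloxy)-6-(methoxymethoxy)phenyllithium | [Li]c1c(OCOC)cc(OCc2ccccc2)cc1OCc1ccccc1 | intermediate
7 | (4R,5R)-2-[2,4-bis(benzyloxy)-6-(methoxymethoxy)benzyl]-4,5-dicyclohexyl-1,3,2-dioxaborolane | COCOc1cc(OCc2ccccc2)cc(OCc2ccccc2)c1CB1O[C@H](C2CCCCC2)[C@@H](C2CCCCC2)O1 | intermediate
8 | (4R,5R)-2-{(1S)-1-chloro-2-[2,4-bis(benzyloxy)-6-(methoxymethoxy)phenyl]ethyl}-4,5-dicyclohexyl-1,3,2-dioxaborolane | COCOc1cc(OCc2ccccc2)cc(OCc2ccccc2)c1C[C@@H](Cl)B1O[C@H](C2CCCCC2)[C@@H](C2CCCCC2)O1 | intermediate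
9 | (4R,5R)-2-{(1R)-1-(benzyloxy)-2-[2,4-bis(benzyloxy)-6-(methoxymethoxy)phenyl]ethyl}-4,5-dicyclohexyl-1,3,2-dioxaborolane | COCOc1cc(OCc2ccccc2)cc(OCc2ccccc2)c1C[C@H](OCc1ccccc1)B1O[C@H](C2CCCCC2)[C@@H](C2CCCCC2)O1 | intermediate
10 | 5-bromo-2-hydroxybenzaldehyde | O=Cc1cc(Br)ccc1O | starting material
11 | 2-(benzyloxy)-5-bromobenzaldehyde | O=Cc1cc(Br)ccc1OCc1ccccc1 | intermediate
12 | 2-(benzyloxy)-5-bromophenyl formate | O=COc1cc(Br)ccc1OCc1ccccc1 | intermediate
13 | 2-(benzyloxy)-5-bromophenol | Oc1cc(Br)ccc1OCc1ccccc1 | intermediate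
14 | [2-(benzyloxy)-5-bromophenoxy]triisopropylsilane | CC(C)[Si](C(C)C)(C(C)C)Oc1cc(Br)ccc1OCc1ccccc1 | intermediate
15 | [4-(benzyloxy)-3-(triisopropylsilyloxy)phenyl]magnesium bromide | CC(C)[Si](C(C)C)(C(C)C)Oc1cc([Mg]Br)ccc1OCc1ccccc1 | intermediate
16 | (4R,5R)-2-{(1S,2S)-2-(benzyloxy)-1-chloro-3-[2,4-bis(benzyloxy)-6-(methoxymethoxy)phenyl]propyl}-4,5-dicyclohexyl-1,3,2-dioxaborolane | Cl[C@@H](B1O[C@H](C2CCCCC2)[C@@H](C2CCCCC2)O1)[C@@H](OCc1ccccc1)Cc1c(OCOC)cc(OCc2ccccc2)cc1OCc1ccccc1 | intermediate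
17 | (4R,5R)-2-{(1S,2S)-2-(benzyloxy)-1-[4-(benzyloxy)-3-(triisopropylsilyloxy)phenyl]-3-[2,4-bis(benzyloxy)-6-(methoxymethoxy)phenyl]propyl}-4,5-dicyclohexyl-1,3,2-dioxaborolane | CC(C)[Si](C(C)C)(C(C)C)Oc1cc(ccc1OCc1ccccc1)[C@H](B1O[C@H](C2CCCCC2)[C@@H](C2CCCCC2)O1)[C@@H](OCc1ccccc1)Cc1c(OCOC)cc(OCc2ccccc2)cc1OCc1ccccc1 | intermediate
18 | (1S,2S)-2-(benzyloxy)-1-[4-(benzyloxy)-3-(triisopropylsilyloxy)phenyl]-3-[2,4-bis(benzyloxy)-6-(methoxymethoxy)phenyl]propan-1-ol | CC(C)[Si](C(C)C)(C(C)C)Oc1cc(ccc1OCc1ccccc1)[C@H](O)[C@@H](OCc1ccccc1)Cc1c(OCOC)cc(OCc2ccccc2)cc1OCc1ccccc1 | intermediate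
19 | bis(trimethylsilyl) ether of 20 (aryl OTMS and carbinol OTMS) | CC(C)[Si](C(C)C)(C(C)C)Oc1cc(ccc1OCc1ccccc1)[C@H](O[Si](C)(C)C)[C@@H](OCc1ccccc1)Cc1c(O[Si](C)(C)C)cc(OCc2ccccc2)cc1OCc1ccccc1 | intermediate
20 | 3,5-bis(benzyloxy)-2-{(2S,3S)-2-(benzyloxy)-3-[4-(benzyloxy)-3-(triisopropylsilyloxy)phenyl]-3-hydroxypropyl}phenol | CC(C)[Si](C(C)C)(C(C)C)Oc1cc(ccc1OCc1ccccc1)[C@H](O)[C@@H](OCc1ccccc1)Cc1c(O)cc(OCc2ccccc2)cc1OCc1ccccc1 | intermediate
21 | (2R,3S)-3,5,7-tris(benzyloxy)-2-[4-(benzyloxy)-3-(triisopropylsilyloxy)phenyl]chromane | CC(C)[Si](C(C)C)(C(C)C)Oc1cc(ccc1OCc1ccccc1)[C@H]1Oc2cc(OCc3ccccc3)cc(OCc3ccccc3)c2C[C@@H]1OCc1ccccc1 | intermediate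
22 | 2-(benzyloxy)-5-[(2R,3S)-3,5,7-tris(benzyloxy)chroman-2-yl]phenol | Oc1cc(ccc1OCc1ccccc1)[C@H]1Oc2cc(OCc3ccccc3)cc(OCc3ccccc3)c2C[C@@H]1OCc1ccccc1 | intermediate
23 | 3,4,5-tris(benzyloxy)benzoic acid | OC(=O)c1cc(OCc2ccccc2)c(OCc2ccccc2)c(OCc2ccccc2)c1 | starting material
24 | 2-(benzyloxy)-5-[(2R,3S)-3,5,7-tris(benzyloxy)chroman-2-yl]phenyl 3,4,5-tris(benzyloxy)benzoate | O=C(Oc1cc(ccc1OCc1ccccc1)[C@H]1Oc2cc(OCc3ccccc3)cc(OCc3ccccc3)c2C[C@@H]1OCc1ccccc1)c1cc(OCc2ccccc2)c(OCc2ccccc2)c(OCc2ccccc2)c1 | intermediate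
25 | 2-hydroxy-5-[(2R,3S)-3,5,7-trihydroxychroman-2-yl]phenyl 3,4,5-trihydroxybenzoate | O=C(Oc1cc([C@H]2Oc3cc(O)cc(O)c3C[C@@H]2O)ccc1O)c1cc(O)c(O)c(O)c1 | target

**Step count**
Total: 16 steps. Longest linear sequence: 11 steps (steps 1, 3, 4, 5, 10, 11, 12, 13, 14, 15, 16).

**Steps most likely to fail**

Step 10. The borates may lose boron and the C3 benzyloxy group by beta-elimination, the alpha-chloride 16 may epimerise by chloride exchange before aryl transfer, or aryl migration may stall if ZnCl2 diverts 15 to an arylzinc species. The fallback makes the C2–C1' bond by carbonyl addition instead of a 1,2-shift. It sets out from 9: the LiCHCl2 insertion is run alone and 16 is isolated after aqueous work-up. Buffered oxidation of the alpha-chloro boronic ester (H2O2, NaHCO3, THF/H2O, 0 °C) should give (S)-2-(benzyloxy)-3-[2,4-bis(benzyloxy)-6-(methoxymethoxy)phenyl]propanal F1. Chelation-controlled addition of 15 (MgBr2·OEt2, CH2Cl2, −78 °C), with magnesium bridging the aldehyde and benzyloxy oxygens and the aryl group entering anti to the arylmethyl substituent, should give the syn carbinol directly. The route is rejoined at 18.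

Step 3. Deprotonation may occur between the two benzyloxy groups or at a benzylic OCH2 instead of next to OMOM, or aryl migration in the hindered borate may be incomplete. The fallback introduces C4 as a formyl carbon whose position is fixed by the free phenol. It sets out from 1: ortho-formylation with MgCl2, Et3N and paraformaldehyde (MeCN, reflux) should give 2,4-bis(benzyloxy)-6-hydroxybenzaldehyde F2. MOMCl/iPr2NEt then gives 2,4-bis(benzyloxy)-6-(methoxymethoxy)benzaldehyde F3, and condensation with TsNHNH2 in MeOH gives the N-tosylhydrazone F4. Base-mediated borylation through the aryldiazomethane (B2pin2, NaH, toluene, 110 °C, then MeOH) gives the pinacol benzylboronate F5. NaIO4/NH4OAc in acetone/H2O removes the pinacol to give [2,4-bis(benzyloxy)-6-(methoxymethoxy)benzyl]boronic acid F6, and condensation with 3 (MgSO4, Et2O) rejoins the route at 7.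

Step 12. The C1 carbinol, benzylic to the para-benzyloxy ring B, may ionise under the silyl triflate, scrambling that centre or closing ring C without stereocontrol. The fallback reverses the order so that the acetal is cleaved before the carbinol exists. It sets out from 17: the same TMSOTf/2,2'-bipyridyl treatment and aqueous work-up on the boronic ester should give the phenol boronic ester (4R,5R)-2-{(1S,2S)-2-(benzyloxy)-1-[4-(benzyloxy)-3-(triisopropylsilyloxy)phenyl]-3-[2,4-bis(benzyloxy)-6-hydroxyphenyl]propyl}-4,5-dicyclohexyl-1,3,2-dioxaborolane F7. Oxidation with H2O2/NaOH (THF, 0 °C) then rejoins the route at 20.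

**Further compounds**
F1 | step 10 | (S)-2-(benzyloxy)-3-[2,4-bis(benzyloxy)-6-(methoxymethoxy)phenyl]propanal | O=C[C@@H](OCc1ccccc1)Cc1c(OCOC)cc(OCc2ccccc2)cc1OCc1ccccc1
F2 | step 3 | 2,4-bis(benzyloxy)-6-hydroxybenzaldehyde | O=Cc1c(O)cc(OCc2ccccc2)cc1OCc1ccccc1
F3 | step 3 | 2,4-bis(benzyloxy)-6-(methoxymethoxy)benzaldehyde | O=Cc1c(OCOC)cc(OCc2ccccc2)cc1OCc1ccccc1
F4 | step 3 | N-tosylhydrazone of 2,4-bis(benzyloxy)-6-(methoxymethoxy)benzaldehyde | Cc1ccc(cc1)S(=O)(=O)N/N=C/c1c(OCOC)cc(OCc2ccccc2)cc1OCc1ccccc1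
F5 | step 3 | 2-[2,4-bis(benzyloxy)-6-(methoxymethoxy)benzyl]-4,4,5,5-tetramethyl-1,3,2-dioxaborolane | COCOc1cc(OCc2ccccc2)cc(OCc2ccccc2)c1CB1OC(C)(C)C(C)(C)O1
F6 | step 3 | [2,4-bis(benzyloxy)-6-(methoxymethoxy)benzyl]boronic acid | COCOc1cc(OCc2ccccc2)cc(OCc2ccccc2)c1CB(O)O
F7 | step 12 | (4R,5R)-2-{(1S,2S)-2-(benzyloxy)-1-[4-(benzyloxy)-3-(triisopropylsilyloxy)phenyl]-3-[2,4-bis(benzyloxy)-6-hydroxyphenyl]propyl}-4,5-dicyclohexyl-1,3,2-dioxaborolane | CC(C)[Si](C(C)C)(C(C)C)Oc1cc(ccc1OCc1ccccc1)[C@H](B1O[C@H](C2CCCCC2)[C@@H](C2CCCCC2)O1)[C@@H](OCc1ccccc1)Cc1c(O)cc(OCc2ccccc2)cc1OCc1ccccc1
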